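Grey looked much like delta: the same E and L, but J at 4.00 equiv against 5.1 equiv. Blue looked like theta, with 0.500 equiv of J against 0.60 equiv.

| flask | E | J | L | remark | time |
|---|---|---|---|---|---|
| theta | 0.20 M | 0.60 equiv | 0.020 M | run made earlier |  |
| delta | 0.20 M | 5.1 equiv | 0.020 M | run made earlier |  |
| blue | 0.20 M | 0.500 equiv | 0.0200 M |  | 4.0 d |
| grey | 0.20 M | 4.00 equiv | 0.0200 M |  | 4.0 d |

- theta (time / d: G / %, Z / %, E / %): 0.625: 1.5, 1.2, 57.6; 1.25: 1.2, 1.8, 55.3; 1.67: 1.2, 1.8, 54.8; 2.50: 0.9, 1.9, 55.1; 3.00: 1.4, 2.1, 54.9; 4.00: 0.8, 2.4, 54.9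
- delta (time / d: G / %, Z / %, E / %): 0.208: 48.3, 5.5, 4.7; 0.625: 82.6, 1.9, 0.2; 1.04: 92.0, 0.3, 0.1; 1.67: 95.4, 0, 0.1; 2.50: 95.6, 0.4, 0.4; 3.00: 95.1, 0.1, 0.1; 4.00: 95.4, 0.6, 0

(readings scatter by 0.3 percentage points)

- which of these holds the largest part of the E at the end of blue (E / X / G / Z)
- which of these holds the largest part of the E at the end of grey (E / X / G / Z)
- how much G is there at the end of grey, in percent of the E charged



Blue was simple. One J converts one E at most, so at least 50.0% of the E stayed as E.

Grey held 4.00 equiv of J against the 3 that a full conversion uses. Delta stood level from 1.67 d, and grey had 4.0 d, so I took grey to finish too. But delta ended with G at 95.4%, E at 0% and Z at 0.6%, so some material had left the path to G. I assumed a side route on L, racing J. The lost share should then follow L over J. I called their proportion the leak factor, a selectivity factor: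

leak factor = lost share × J charged / L charged = 2.35 (delta)

lost share in grey = 5.86%, so G = 94.1%

This uses charged J, although J falls during a run.

The forecast named E for blue and G for grey, with G at 93% (88% to 96%): “Delta plateaus at 95.4%, so I expect G slightly lower, about 93%.” My figure stood higher than its figure.

The flasks gave E for blue, at 60.8%, and G for grey, with G at 94.2%.

    X + L → D (k = 0.0410 M⁻¹ min⁻¹)
    J + X → Z (k = 0.0190 M⁻¹ min⁻¹)
    E + J → X (k = 0.0140 M⁻¹ min⁻¹)
    J + Z → G (k = 0.0350 M⁻¹ min⁻¹)
    Z ⇌ Q (K = 4.90, k = 0.0450 min⁻¹)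

Grey had come to rest. At 40.0 d G stood at 94.3%, and D stayed at 5.69%. The remaining Z, 0.0106%, and Q, 0.0596%, fell to 0% and 0%. At 4.00 d the slowest mode of grey had a half-life of 0.408 d. A later reading of G in grey made no difference. My estimated lost share for grey was 5.86%, and D in grey stood at 5.69%.

In the neighbour with E at 0.050 M, J stayed at 4.00 equiv and L at 0.0200 M, so the leak factor gave a lost share of 23.5%. That flask gave D at 19.4% and G at 73.2%, with 7.28% still in Z and Q.

The earlier runs and the new flask are simulated for substances that don't exist; noise was put on by code.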